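**Plan**
- Ring A numbering follows the target: C1 carbonyl, C2/C6 OH, C3/C5 prenyl, C4 OMe. The only link between the rings is the ketone carbon. It is bonded to C1 of fully substituted ring A (between the C2 and C6 oxygens) and to C1' of ring B (oxygen at C4'), and carbon monoxide can supply such a one-atom link.
- Retrosynthesis: remove three MOM ethers, then cut C1–C(=O) and C(=O)–C1' together (aryl iodide + CO + arylboronic acid). Next cut C1–I, then the C5–prenyl and C3–prenyl bonds, which leads back to 5-methoxyresorcinol.
- Forward: no ring is built, since both benzene rings are bought. Ring A is filled by directed metalations in the order C1 (silyl block), C3, C5, C1 (unblock, iodide). The rings are joined through CO in the penultimate step.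
- Stereochemistry: none to control. The target has no stereocentre and both alkenes end in gem-dimethyl groups.

Key step: step 7

Assumption: 4-(methoxymethoxy)phenylboronic acid is a catalogue compound and is used as bought, because its MOM ether is stable to the basic coupling medium.

**Step 1**
Reactants: 1 5-methoxyresorcinol (3,5-dihydroxyanisole)
Product: 2 1-methoxy-3,5-bis(methoxymethoxy)benzene
Conditions: NaH (2.5 equiv), MOMCl (2.5 equiv), DMF, 0 °C to rt
Reagents that add atoms: chloromethyl methyl ether (MOMCl), COCCl
Why: Williamson-type O-alkylation of both sodium phenoxides with the reactive α-chloro ether should give the base-stable acetals that later direct the metalations.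

**Step 2**
Reactants: 2 1-methoxy-3,5-bis(methoxymethoxy)benzene
Product: 4 [4-methoxy-2,6-bis(methoxymethoxy)phenyl]trimethylsilane, via C1-aryllithium 3 (not isolated)
Conditions: n-BuLi (1.1 equiv), THF, 0 °C; then Me3SiCl, −78 °C to rt
Reagents that add atoms: chlorotrimethylsilane, C[Si](C)(C)Cl
Why: Directed ortho-metalation should occur at the C–H between the two OMOM groups, the only site where lithium is chelated by two acetal oxygens, and the silyl quench blocks it for the next two metalations.

**Step 3**
Reactants: 4 [4-methoxy-2,6-bis(methoxymethoxy)phenyl]trimethylsilane; 5 prenyl bromide (1-bromo-3-methylbut-2-ene)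
Product: 8 [4-methoxy-2,6-bis(methoxymethoxy)-3-(3-methylbut-2-enyl)phenyl]trimethylsilane, via C3-aryllithium 6 (not isolated), via C3-arylcopper 7 (not isolated)
Conditions: n-BuLi (1.15 equiv), THF, 0 °C; CuBr·SMe2 (1.2 equiv), −78 to −30 °C; 5 (1.3 equiv), −78 °C to rt
Reagents that add atoms: none
Why: Directed ortho-metalation at one of the two equivalent C–H sites flanked by OMe and OMOM, transmetalation to the weakly basic arylcopper and SN2-type allylation at the unhindered CH2 of 5 should give the linear prenyl arene without proton transfer from the product.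

**Step 4**
Reactants: 8 [4-methoxy-2,6-bis(methoxymethoxy)-3-(3-methylbut-2-enyl)phenyl]trimethylsilane; 5 prenyl bromide
Product: 11 [4-methoxy-2,6-bis(methoxymethoxy)-3,5-bis(3-methylbut-2-enyl)phenyl]trimethylsilane, via C5-aryllithium 9 (not isolated), via C5-arylcopper 10 (not isolated)
Conditions: n-BuLi (1.1 equiv), THF, −20 to 0 °C; CuBr·SMe2 (1.2 equiv), −78 to −30 °C; 5 (1.3 equiv), −78 °C to rt
Reagents that add atoms: none
Why: The same directed ortho-metalation and copper-mediated allylation acts on the last ring C–H, where precoordination of n-BuLi to the flanking OMe and OMOM oxygens should make ring lithiation faster than removal of the benzylic–allylic protons of the first prenyl group.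

**Step 5**
Reactants: 11 [4-methoxy-2,6-bis(methoxymethoxy)-3,5-bis(3-methylbut-2-enyl)phenyl]trimethylsilane
Product: 12 3-methoxy-1,5-bis(methoxymethoxy)-2,4-bis(3-methylbut-2-enyl)benzene
Conditions: Bu4NF·3H2O (3 equiv), THF, 55 °C
Reagents that add atoms: none
Why: In this fluoride-induced protodesilylation, attack at silicon expels an aryl anion that is stabilised by its two ortho oxygens and freed from severe crowding, water protonates it, and MOM ethers and prenyl groups are inert to the medium.

**Step 6**
Reactants: 12 3-methoxy-1,5-bis(methoxymethoxy)-2,4-bis(3-methylbut-2-enyl)benzene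
Product: 14 2-iodo-5-methoxy-1,3-bis(methoxymethoxy)-4,6-bis(3-methylbut-2-enyl)benzene, via C1-aryllithium 13 (not isolated)
Conditions: n-BuLi (1.1 equiv), THF, −20 to 0 °C; I2 (1.2 equiv) in THF, −78 °C; aq. Na2S2O3 work-up
Reagents that add atoms: iodine, II
Why: Directed ortho-metalation at the unmasked C–H between the two OMOM groups (the sole ring hydrogen and the best chelated site) followed by iodination of the aryllithium should give the iodide, since iodine does not add irreversibly to trisubstituted alkenes in the cold.

**Step 7**
Reactants: 14 2-iodo-5-methoxy-1,3-bis(methoxymethoxy)-4,6-bis(3-methylbut-2-enyl)benzene; 15 carbon monoxide; 16 4-(methoxymethoxy)phenylboronic acid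
Product: 17 [4-methoxy-2,6-bis(methoxymethoxy)-3,5-bis(3-methylbut-2-enyl)phenyl][4-(methoxymethoxy)phenyl]methanone
Conditions: PdCl2(IPr)(3-chloropyridine) (3 mol %; IPr = 1,3-bis(2,6-diisopropylphenyl)imidazol-2-ylidene), Cs2CO3 (3 equiv), CO (4 bar), 16 (2 equiv), PhCl, 80 °C
Reagents that add atoms: none
Why: This is a carbonylative Suzuki–Miyaura coupling, a reaction type established for 2,6-disubstituted aryl iodides with bulky carbene–palladium catalysts. Zerovalent palladium released from the precatalyst inserts into the C1–I bond of 14, and migratory insertion of CO then forms C1–C(carbonyl) and an aroylpalladium iodide whose metal sits one atom outside the pocket of the two ortho OMOM groups. The carbonate-activated boronate of 16, unhindered at C1', transmetalates to this complex, and reductive elimination forms C(carbonyl)–C1' and returns zerovalent palladium. No ring is closed and no stereocentre is created. The selectivity required is ketone over direct biaryl, and the substrate secures it because the C2/C6 ethers, buttressed by the C3/C5 prenyl groups, hold back transmetalation at the arylpalladium stage far more than uptake of the small CO ligand, an advantage reinforced by the CO pressure. The medium is basic and free of Lewis acid, so the MOM acetals persist, and the trisubstituted prenyl alkenes, meta to C1, are poor acceptors for acylpalladium.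

**Step 8**
Reactants: 17 [4-methoxy-2,6-bis(methoxymethoxy)-3,5-bis(3-methylbut-2-enyl)phenyl][4-(methoxymethoxy)phenyl]methanone
Product: 18 vismiaphenone D, [2,6-dihydroxy-4-methoxy-3,5-bis(3-methylbut-2-enyl)phenyl](4-hydroxyphenyl)methanone
Conditions: HCl (conc. aq., catalytic), MeOH, rt to 40 °C, stopped at full conversion with aq. NaHCO3
Reagents that add atoms: none
Why: Acid-catalysed transacetalisation (methanolysis) of the three aryl MOM acetals runs at an acidity too low to protonate the trisubstituted alkenes, and the freed C2/C6 hydroxyls are hydrogen-bonded to the ketone, which disfavours chroman closure.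

**Compound list**
1 | 5-methoxyresorcinol | COc1cc(O)cc(O)c1 | starting material
2 | 1-methoxy-3,5-bis(methoxymethoxy)benzene | COCOc1cc(OC)cc(OCOC)c1 | intermediate
3 | [4-methoxy-2,6-bis(methoxymethoxy)phenyl]lithium | [Li]c1c(OCOC)cc(OC)cc1OCOC | intermediate
4 | [4-methoxy-2,6-bis(methoxymethoxy)phenyl]trimethylsilane | COCOc1cc(OC)cc(OCOC)c1[Si](C)(C)C | intermediate
5 | prenyl bromide (1-bromo-3-methylbut-2-ene) | CC(C)=CCBr | starting material
6 | [6-methoxy-2,4-bis(methoxymethoxy)-3-(trimethylsilyl)phenyl]lithium | [Li]c1c(OC)cc(OCOC)c([Si](C)(C)C)c1OCOC | intermediate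
7 | [6-methoxy-2,4-bis(methoxymethoxy)-3-(trimethylsilyl)phenyl]copper | [Cu]c1c(OC)cc(OCOC)c([Si](C)(C)C)c1OCOC | intermediate
8 | [4-methoxy-2,6-bis(methoxymethoxy)-3-(3-methylbut-2-enyl)phenyl]trimethylsilane | COc1cc(OCOC)c([Si](C)(C)C)c(OCOC)c1CC=C(C)C | intermediate
9 | [6-methoxy-2,4-bis(methoxymethoxy)-5-(3-methylbut-2-enyl)-3-(trimethylsilyl)phenyl]lithium | [Li]c1c(OC)c(CC=C(C)C)c(OCOC)c([Si](C)(C)C)c1OCOC | intermediate
10 | [6-methoxy-2,4-bis(methoxymethoxy)-5-(3-methylbut-2-enyl)-3-(trimethylsilyl)phenyl]copper | [Cu]c1c(OC)c(CC=C(C)C)c(OCOC)c([Si](C)(C)C)c1OCOC | intermediate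
11 | [4-methoxy-2,6-bis(methoxymethoxy)-3,5-bis(3-methylbut-2-enyl)phenyl]trimethylsilane | COc1c(CC=C(C)C)c(OCOC)c([Si](C)(C)C)c(OCOC)c1CC=C(C)C | intermediate
12 | 3-methoxy-1,5-bis(methoxymethoxy)-2,4-bis(3-methylbut-2-enyl)benzene | COc1c(CC=C(C)C)c(OCOC)cc(OCOC)c1CC=C(C)C | intermediate
13 | [4-methoxy-2,6-bis(methoxymethoxy)-3,5-bis(3-methylbut-2-enyl)phenyl]lithium | COc1c(CC=C(C)C)c(OCOC)c([Li])c(OCOC)c1CC=C(C)C | intermediate
14 | 2-iodo-5-methoxy-1,3-bis(methoxymethoxy)-4,6-bis(3-methylbut-2-enyl)benzene | COc1c(CC=C(C)C)c(OCOC)c(I)c(OCOC)c1CC=C(C)C | intermediate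
15 | carbon monoxide | [C-]#[O+] | starting material
16 | 4-(methoxymethoxy)phenylboronic acid | COCOc1ccc(B(O)O)cc1 | starting material
17 | [4-methoxy-2,6-bis(methoxymethoxy)-3,5-bis(3-methylbut-2-enyl)phenyl][4-(methoxymethoxy)phenyl]methanone | COc1c(CC=C(C)C)c(OCOC)c(C(=O)c2ccc(OCOC)cc2)c(OCOC)c1CC=C(C)C | intermediate
18 | vismiaphenone D | COc1c(CC=C(C)C)c(O)c(C(=O)c2ccc(O)cc2)c(O)c1CC=C(C)C | target

Total step count: 8. Longest linear sequence: 8 steps (1 to 18).

**Steps most likely to fail**

**Step 7.** Transmetalation at the crowded aroylpalladium stage may lag. Loss of CO with direct aryl–aryl coupling, capture of the acyl complex by hydroxide, or reductive loss of iodine could then take over. The fallback sets out from 12 and comes back at 17, and it brings in the ketone carbon at the aldehyde oxidation level on ring B. Compound 12 is lithiated as in step 6 to aryllithium 13, which is added at −78 °C in THF to commercial 4-(methoxymethoxy)benzaldehyde. This should give racemic [4-methoxy-2,6-bis(methoxymethoxy)-3,5-bis(3-methylbut-2-enyl)phenyl][4-(methoxymethoxy)phenyl]methanol F1. Oxidation of this doubly benzylic alcohol with Dess–Martin periodinane buffered with NaHCO3 in CH2Cl2 then gives 17. Addition to an aldehyde cannot over-add and the oxidation is neutral, so the prenyl and MOM groups are safe.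

**Step 4.** Deprotonation of the benzylic–allylic CH2 of the first prenyl group may compete with ring metalation, and some attack at the tertiary terminus of the allyl bromide is conceivable. The fallback sets out from 1 and comes back at 14. It avoids all organolithium chemistry on prenylated arenes by delivering both prenyl groups from oxygen.
- Iodination of 1 between the two hydroxyls (I2, NaHCO3, H2O–THF, 0 °C) gives 2-iodo-5-methoxybenzene-1,3-diol F2.
- Copper-catalysed etherification with 3-chloro-3-methylbut-1-yne (CuCl2·2H2O cat., DBU, MeCN, 0 °C) gives 2-iodo-5-methoxy-1,3-bis[(2-methylbut-3-yn-2-yl)oxy]benzene F3.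
- Semihydrogenation (H2, Pd on CaCO3 poisoned with Pb(OAc)2, quinoline, EtOAc) gives 2-iodo-5-methoxy-1,3-bis[(2-methylbut-3-en-2-yl)oxy]benzene F4.
- Heating in N,N-diethylaniline at about 130 °C triggers two aromatic Claisen rearrangements. These can end only at C4 and C6 because C2 carries iodine, and they give 2-iodo-5-methoxy-4,6-bis(3-methylbut-2-enyl)benzene-1,3-diol F5.
- MOM protection under the conditions of step 1 gives 14.

**Step 8.** The liberated ortho phenols may add across the neighbouring prenyl double bonds under acid (chroman closure), or the 4'-acetal may be cleaved incompletely at the acidity the alkenes tolerate. The fallback sets out from 17 and comes back at 18, and it replaces Brønsted-acid solvolysis by a silylative exchange under non-acidic conditions. Me3SiOTf and 2,2'-bipyridyl in MeCN (0 °C to rt) convert the aryl MOM ethers into the silyl ethers. The product is [4-methoxy-3,5-bis(3-methylbut-2-enyl)-2,6-bis(trimethylsilyloxy)phenyl][4-(trimethylsilyloxy)phenyl]methanone F6. Adding water to the same flask hydrolyses F6 to 18.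

**Further compounds**
F1 | step 7 | [4-methoxy-2,6-bis(methoxymethoxy)-3,5-bis(3-methylbut-2-enyl)phenyl][4-(methoxymethoxy)phenyl]methanol (racemic) | COc1c(CC=C(C)C)c(OCOC)c(C(O)c2ccc(OCOC)cc2)c(OCOC)c1CC=C(C)C
F2 | step 4 | 2-iodo-5-methoxybenzene-1,3-diol | COc1cc(O)c(I)c(O)c1
F3 | step 4 | 2-iodo-5-methoxy-1,3-bis[(2-methylbut-3-yn-2-yl)oxy]benzene | COc1cc(OC(C)(C)C#C)c(I)c(OC(C)(C)C#C)c1
F4 | step 4 | 2-iodo-5-methoxy-1,3-bis[(2-methylbut-3-en-2-yl)oxy]benzene | COc1cc(OC(C)(C)C=C)c(I)c(OC(C)(C)C=C)c1
F5 | step 4 | 2-iodo-5-methoxy-4,6-bis(3-methylbut-2-enyl)benzene-1,3-diol | COc1c(CC=C(C)C)c(O)c(I)c(O)c1CC=C(C)C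
F6 | step 8 | [4-methoxy-3,5-bis(3-methylbut-2-enyl)-2,6-bis(trimethylsilyloxy)phenyl][4-(trimethylsilyloxy)phenyl]methanone | COc1c(CC=C(C)C)c(O[Si](C)(C)C)c(C(=O)c2ccc(O[Si](C)(C)C)cc2)c(O[Si](C)(C)C)c1CC=C(C)C
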